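## Analysis of the target

(7'S,8'S)-Nocomtal (11) is a 1,4-benzodioxane neolignan. Its benzo part is ring A, which carries a methoxy group at C3 and an (E)-propenal chain at C1. Of the two sp3 carbons of the dioxane, C7' bears the 4-hydroxy-3-methoxyphenyl (guaiacyl) ring and is bonded to O5, and C8' bears the hydroxymethyl carbon C9' and is bonded to O4. These adjacent carbons are the only stereocentres. Both are S, which places the guaiacyl ring and the CH2OH group trans on the dioxane ring and corresponds to a threo open-chain arylglycerol ether. The sensitive groups are the enal, the free phenol and the C7'–O5 bond, a benzylic aryl ether para to a phenolic oxygen that can ionise towards a quinone methide and so epimerise C7'. The synthesis is hard because the two aryl ether bonds must form with the right regiochemistry (O4 to C8', O5 to C7'), because two contiguous oxygenated centres must be set in one absolute sense next to an electron-rich arene, and because C9' and the ring A side chain end at different oxidation levels. The route rests on C8': it carries O4, C9' and C7', so a ring A phenol, a two-carbon unit and a guaiacyl aldehyde can all be joined at this one carbon, and a bromide already present at C5 then allows the O5–C7' side of the ring to be closed without touching either stereocentre.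

## Retrosynthetic reasoning

The last bond cut is the O–CH2 bond of a benzyl ether on the guaiacyl oxygen, which leads from 11 back to 10. The phenol stays masked to the end for two reasons: once free it makes the C7'–O5 bond prone to quinone-methide ionisation, and a free phenol would compete for the carbenoid in the key step. The forward step must remove the benzyl group without reducing the enal, so a low-temperature Lewis-acid cleavage is used instead of hydrogenolysis.

The C=C bond of the enal in 10 is cut next, giving the ring A aldehyde 9 and a two-carbon formyl unit. The enal is the most electrophilic group of the target and should exist for as few steps as possible. A Wittig reaction with a stabilised ylide sets the E geometry.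

Aldehyde 9 is traced to diol 8 and then to diester 7 by changes of oxidation level only. Carrying both C9' and the ring A carbon as esters has two gains. The ring A substituent cannot act as a second aldehyde in the key step, and a C9' ester, unlike a free C9' alcohol, cannot compete with the C7' hydroxyl in the ring closure. Forward, one hydride reduction takes both esters to 8, and a benzylic-selective oxidation returns only the ring A carbinol to aldehyde 9.

In 7 the O5–C5 aryl–oxygen bond is cut, which opens the dioxane to the bromo alcohol 6. This bond is chosen over C7'–O5 because forming it leaves the C7'–O bond intact, so the configuration of 6 is carried into the ring with retention. A closure by displacement at C7' would have to invert a benzylic centre that ionises easily. The forward reaction is a copper-catalysed intramolecular O-arylation forming a six-membered ring; a threo 6 gives the trans ring.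

Adduct 6 is cut at the two bonds that meet at C8', O4–C8' and C7'–C8'. This divides it into ring A phenol 3, diazoester 4 as the C8'–C9' unit and aldehyde 2, three pieces that are bought or made in one step. It also settles the regiochemistry of the dioxane at the outset, since C8' is bonded to O4 from the moment it becomes sp3. Forward, a rhodium carbenoid from 4 must be captured by the oxygen of 3 to give ylide 5, and 5 must add to 2 under the control of a chiral Brønsted acid before it collapses by proton transfer. The step must deliver the threo adduct in the (2R,3S) series. The C5 bromide of 3 is a spectator here and the handle for the ring closure.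

Aldehyde 2 is the benzyl ether of vanillin 1; the O–benzyl bond is formed by a Williamson alkylation.

## Alternatives that were turned down

Alternative 1: The dioxane is opened at O5–C7' in the oxidative sense. The precursor is the open-chain ether A2, in which C8' already carries O4 and the silyl-protected C9' as a single enantiomer, C7' is a methylene group, and both the guaiacyl phenol and the ring A C5 phenol are free. In the forward key step a silver oxidant converts the guaiacyl phenol into the para-quinone methide at C7', and the C5 phenol adds to C7' in a 6-exo-trig closure to give the trans benzodioxane A1.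
- For: the closure is mild and biomimetic, and the trans relation follows from reversible addition under the influence of C8'. A1 already has the guaiacyl phenol free, so no debenzylation is needed at the end. On this point it is stronger than the chosen route, whose last step exposes the finished enal to a Lewis acid.
- Against: A2 must be assembled by etherification of the hindered ring A phenol with an enantiopure secondary carbinol, and two ring A oxygens must be told apart by protecting groups, so the controlling stereocentre is bought in a separate multistep sequence. Oxidation of a plain 4-alkylguaiacol to its quinone methide is slow without extended conjugation and competes with oxidation of the second phenol. The quinone methide has a C8' hydrogen next to O4, so tautomerisation to the aryl enol ether would erase C8'.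
- Comparison: the chosen strategy reaches the same ring in fewer steps by creating C8' with all three of its bonds in one operation, and it offers catalyst control where this alternative offers substrate control over C7' only.

Alternative 2: C7'–C8' and the O–C9' bond are cut together. A Paternò–Büchi [2+2] photocycloaddition between the acetate-protected aldehyde A5 and the ring A aryl vinyl ether A4 would give the 2-aryl-3-aryloxyoxetane A3, the aldehyde oxygen bonding to the CH2 terminus as expected for the more stabilised 1,4-biradical. After removal of the methoxymethyl group from O5, the phenol would open the strained oxetane at the benzylic C7', closing the dioxane and freeing C9' as the alcohol.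
- For: the cycloaddition is fully atom-economic and C9' arrives at the alcohol oxidation level, so the reduction and re-oxidation of the chosen route are not needed. In redox economy this alternative is the stronger one.
- Against: nothing in the photoreaction controls absolute configuration, so A3 is racemic and a resolution would have to be added. 4-Oxygenated benzaldehydes have low-lying π,π* triplet states and are poor partners in this cycloaddition. A3 forms as a mixture of C7' epimers, of which only one gives the trans ring by invertive opening, and an acid-promoted opening through the benzylic cation loses that stereospecificity. A4 needs a vinylation of the hindered phenol and separate protection of O5.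
- Comparison: the chosen strategy also stakes its yield on one unprecedented step, but that step has a handle for absolute stereocontrol and a fallback in known chemistry, which a racemic photocycloaddition does not.

Alternative 3: Both aryl–oxygen bonds, C4–O4 and C5–O5, are cut. This gives the threo diol ester A7, available by asymmetric dihydroxylation, and the ring A electrophile A8, a 4-fluoro-5-bromo benzaldehyde. Forward, the C8' hydroxyl of A7 displaces fluoride para to the formyl group, and a copper-catalysed coupling of the C7' hydroxyl with the C5 bromide then closes the dioxane, both with retention, to give A6.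
- For: the two stereocentres come from one of the most dependable enantioselective reactions known, every step has close precedent, and the ring A carbon is already an aldehyde. In certainty of the stereochemical outcome this alternative is clearly stronger than the chosen strategy.
- Against: the two secondary hydroxyls of A7 must be told apart in the substitution step, and attack by the C7' hydroxyl leads after closure to the regioisomeric benzodioxane. The strong base needed acts on a β-hydroxy ester that can undergo retro-aldol cleavage and C8' epimerisation. The fluoride of A8 is flanked by bromine and methoxy and activated by one formyl group only. A6 holds an ester and an aldehyde at once, so the reduction of C9' needs a protecting or redox detour, and A8 itself has to be made.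
- Comparison: the chosen strategy shares the copper ring closure but fixes the regiochemistry by construction, because C8' is bonded to O4 when it is created, and it joins three simple pieces in one step. What it gives up in precedent it covers with an auxiliary-based aldol route to the same intermediate 6.

Key step: step 2

## Route

Assumption: phenol 3 is taken as a purchasable compound, and the antipode of the phosphoric acid in step 2 that leads to the (2R,3S) adduct is fixed in a first trial with both commercial antipodes, since its sense of induction on this new combination of substrates cannot be predicted with confidence.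

Step 1
Reactants: 1 vanillin (4-hydroxy-3-methoxybenzaldehyde)
Product: 2 4-(benzyloxy)-3-methoxybenzaldehyde (O-benzylvanillin)
Conditions: BnBr, K2CO3, DMF, rt
Reagents that add atoms: benzyl bromide, BrCc1ccccc1
Why: Williamson ether synthesis on the vanillin phenoxide; the benzyl ether keeps this phenol from capturing the carbenoid in step 2 and is inert to the copper, hydride and MnO2 steps that follow.

Step 2
Reactants: 3 methyl 3-bromo-4-hydroxy-5-methoxybenzoate (methyl 5-bromovanillate), 4 ethyl diazoacetate, 2 4-(benzyloxy)-3-methoxybenzaldehyde
Product: 6 ethyl (2R,3S)-3-[4-(benzyloxy)-3-methoxyphenyl]-2-[2-bromo-6-methoxy-4-(methoxycarbonyl)phenoxy]-3-hydroxypropanoate, via oxonium ylide 5 (not isolated)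
Conditions: Rh2(OAc)4 (2 mol%), 3,3'-bis(2,4,6-triisopropylphenyl)-1,1'-binaphthyl-2,2'-diyl hydrogen phosphate (TRIP, 10 mol%), 4 Å MS, CH2Cl2, 0 °C, 4 (1.5 equiv) added over 6 h to 3 and 2 (1.5 equiv)
Reagents that add atoms: none
Why: Proposed new method: Rh2(OAc)4 converts 4 into an electrophilic rhodium carbenoid, the phenolic oxygen of 3 adds to it to give the protic oxonium ylide 5 (in equilibrium with the enol whose O–H lies cis to the aryloxy group, because the proton is passed on within the ylide), and this nucleophile attacks aldehyde 2, activated by hydrogen bonding to the phosphoric acid, before the 1,2-proton shift that would end in plain O–H insertion. The closest known reaction type is the three-component aldol- and Mannich-type trapping of alcohol-derived oxonium ylides from aryldiazoacetates under dirhodium tetraacetate with a chiral phosphoric acid or chiral Lewis acid; a phenol, an acceptor-only diazoacetate and an electron-rich aldehyde have not been combined in this way. Two bonds form, O4–C8' and C7'–C8', and no ring is closed. Both stereocentres arise in the C–C bond-forming event and both are controlled by the acid: it is expected to hold the ylide or enol O–H on its P=O oxygen and the aldehyde on its P–OH group, so that its 3,3'-aryl groups choose the aldehyde face (C7') and the cis enol geometry in this closed assembly sets C8' syn to C7', which is the threo relation. The step needs three selectivities: trapping over proton transfer, threo over erythro, and one absolute sense. Trapping is helped by slow addition of 4, an excess of 2 and the two ortho substituents of 3, which crowd the oxonium centre and should slow the intermolecular proton shuttle; chemoselectivity for 2 is secured because ring A carries an ester and not an aldehyde and the guaiacyl phenol is benzylated; the C5 bromide is inert to the carbenoid and is kept for the ring closure.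

Step 3
Reactants: 6 ethyl (2R,3S)-3-[4-(benzyloxy)-3-methoxyphenyl]-2-[2-bromo-6-methoxy-4-(methoxycarbonyl)phenoxy]-3-hydroxypropanoate
Product: 7 2-ethyl 6-methyl (2R,3S)-3-[4-(benzyloxy)-3-methoxyphenyl]-8-methoxy-2,3-dihydro-1,4-benzodioxine-2,6-dicarboxylate (trans)
Conditions: CuI (10 mol%), 3,4,7,8-tetramethyl-1,10-phenanthroline (20 mol%), Cs2CO3, toluene, 90 °C
Reagents that add atoms: none
Why: Ullmann-type intramolecular C–O coupling: the alkoxide of the C7' hydroxyl binds monovalent copper, which activates the C5–Br bond and releases the aryl ether, closing the six-membered dioxane. The C7'–O bond is never broken, so C7' keeps its configuration and the threo adduct gives the trans ring; the C9' ester leaves the C7' hydroxyl as the only nucleophile, so only one benzodioxane can form.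

Step 4
Reactants: 7 2-ethyl 6-methyl (2R,3S)-3-[4-(benzyloxy)-3-methoxyphenyl]-8-methoxy-2,3-dihydro-1,4-benzodioxine-2,6-dicarboxylate
Product: 8 [(2S,3S)-3-[4-(benzyloxy)-3-methoxyphenyl]-8-methoxy-2,3-dihydro-1,4-benzodioxine-2,6-diyl]dimethanol
Conditions: LiAlH4, THF, 0 °C
Reagents that add atoms: none
Why: Hydride reduction of both esters to primary alcohols; hydride addition is faster than enolisation at 0 °C, so C8' is not epimerised, and its descriptor changes from R to S only because C9' drops in CIP rank.

Step 5
Reactants: 8 [(2S,3S)-3-[4-(benzyloxy)-3-methoxyphenyl]-8-methoxy-2,3-dihydro-1,4-benzodioxine-2,6-diyl]dimethanol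
Product: 9 (2S,3S)-3-[4-(benzyloxy)-3-methoxyphenyl]-2-(hydroxymethyl)-8-methoxy-2,3-dihydro-1,4-benzodioxine-6-carbaldehyde
Conditions: activated MnO2 (excess), CH2Cl2, rt
Reagents that add atoms: none
Why: Heterogeneous MnO2 oxidation is selective for benzylic over saturated primary alcohols, so only the ring A carbinol becomes the aldehyde and the C9' alcohol and the benzyl ether stay untouched.

Step 6
Reactants: 9 (2S,3S)-3-[4-(benzyloxy)-3-methoxyphenyl]-2-(hydroxymethyl)-8-methoxy-2,3-dihydro-1,4-benzodioxine-6-carbaldehyde
Product: 10 (2E)-3-[(2S,3S)-3-[4-(benzyloxy)-3-methoxyphenyl]-2-(hydroxymethyl)-8-methoxy-2,3-dihydro-1,4-benzodioxin-6-yl]prop-2-enal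
Conditions: Ph3P=CHCHO (1.3 equiv), toluene, 80 °C
Reagents that add atoms: (triphenylphosphoranylidene)acetaldehyde, O=CC=P(c1ccccc1)(c1ccccc1)c1ccccc1
Why: Wittig olefination with a formyl-stabilised ylide, which gives the (E)-enal; the free C9' alcohol does not interfere, and limiting the ylide keeps the product enal from being homologated a second time.

Step 7
Reactants: 10 (2E)-3-[(2S,3S)-3-[4-(benzyloxy)-3-methoxyphenyl]-2-(hydroxymethyl)-8-methoxy-2,3-dihydro-1,4-benzodioxin-6-yl]prop-2-enal
Product: 11 (7'S,8'S)-nocomtal, (2E)-3-[(2S,3S)-3-(4-hydroxy-3-methoxyphenyl)-2-(hydroxymethyl)-8-methoxy-2,3-dihydro-1,4-benzodioxin-6-yl]prop-2-enal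
Conditions: BCl3 (3 equiv), pentamethylbenzene (3 equiv), CH2Cl2, −78 °C; then MeOH/H2O
Reagents that add atoms: none
Why: Lewis-acid debenzylation: BCl3 cleaves the aryl benzyl ether at −78 °C and pentamethylbenzene captures the benzyl cation by Friedel–Crafts alkylation, so the enal is not reduced and the electron-rich rings are not benzylated. The aryl methyl ethers and the two stereocentres should survive at this temperature; the C9' borate is hydrolysed on work-up.

## Compound list

1 | vanillin (4-hydroxy-3-methoxybenzaldehyde) | COc1cc(C=O)ccc1O | starting material
2 | 4-(benzyloxy)-3-methoxybenzaldehyde (O-benzylvanillin) | COc1cc(C=O)ccc1OCc1ccccc1 | intermediate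
3 | methyl 3-bromo-4-hydroxy-5-methoxybenzoate (methyl 5-bromovanillate) | COC(=O)c1cc(Br)c(O)c(OC)c1 | starting material
4 | ethyl diazoacetate | CCOC(=O)C=[N+]=[N-] | starting material
5 | oxonium ylide from 3 and the carbenoid of 4 (drawn free; it may stay bound to rhodium or pass into its enol) | CCOC(=O)[CH-][OH+]c1c(Br)cc(C(=O)OC)cc1OC | intermediate
6 | ethyl (2R,3S)-3-[4-(benzyloxy)-3-methoxyphenyl]-2-[2-bromo-6-methoxy-4-(methoxycarbonyl)phenoxy]-3-hydroxypropanoate (threo; 7'S,8'R) | COc1cc([C@H](O)[C@@H](Oc2c(Br)cc(C(=O)OC)cc2OC)C(=O)OCC)ccc1OCc1ccccc1 | intermediate
7 | 2-ethyl 6-methyl (2R,3S)-3-[4-(benzyloxy)-3-methoxyphenyl]-8-methoxy-2,3-dihydro-1,4-benzodioxine-2,6-dicarboxylate (trans) | COc1cc([C@@H]2Oc3cc(C(=O)OC)cc(OC)c3O[C@H]2C(=O)OCC)ccc1OCc1ccccc1 | intermediate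
8 | [(2S,3S)-3-[4-(benzyloxy)-3-methoxyphenyl]-8-methoxy-2,3-dihydro-1,4-benzodioxine-2,6-diyl]dimethanol | COc1cc([C@@H]2Oc3cc(CO)cc(OC)c3O[C@H]2CO)ccc1OCc1ccccc1 | intermediate
9 | (2S,3S)-3-[4-(benzyloxy)-3-methoxyphenyl]-2-(hydroxymethyl)-8-methoxy-2,3-dihydro-1,4-benzodioxine-6-carbaldehyde | COc1cc([C@@H]2Oc3cc(C=O)cc(OC)c3O[C@H]2CO)ccc1OCc1ccccc1 | intermediate
10 | (2E)-3-[(2S,3S)-3-[4-(benzyloxy)-3-methoxyphenyl]-2-(hydroxymethyl)-8-methoxy-2,3-dihydro-1,4-benzodioxin-6-yl]prop-2-enal | COc1cc([C@@H]2Oc3cc(/C=C/C=O)cc(OC)c3O[C@H]2CO)ccc1OCc1ccccc1 | intermediate
11 | (7'S,8'S)-nocomtal | COc1cc([C@@H]2Oc3cc(/C=C/C=O)cc(OC)c3O[C@H]2CO)ccc1O | target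

## Step count and least certain steps

Total step count: 7. Longest linear sequence: 7 steps (1 to 11).

**Step 2 (key step).** The most likely failure is that proton transfer within the ylide outruns its addition to the aldehyde, so that simple O–H insertion dominates. An acceptor-only carbenoid gives a short-lived ylide, the phosphoric acid can itself shuttle the proton, and an electron-rich aldehyde is a weak electrophile. A second risk is poor facial or threo/erythro selectivity, because the aldehyde is only loosely held by the acid. The fallback uses known chemistry and sets out from 3.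
- Alkylation of 3 with (4R)-4-benzyl-3-(bromoacetyl)-1,3-oxazolidin-2-one (K2CO3, acetone) gives the N-(aryloxyacetyl)oxazolidinone F1.
- An Evans syn-aldol reaction of F1 (Bu2BOTf, iPr2NEt, CH2Cl2, −78 to 0 °C) with aldehyde 2 gives the syn adduct imide F2. By analogy with the established facial preference of this auxiliary class, the (4R)-auxiliary should deliver the (2R,3S) configuration.
- Ethanolysis of F2 with bromomagnesium ethoxide (EtMgBr, EtOH, 0 °C) releases the auxiliary and comes back to the route at 6.

**Step 3.** The most likely failure is base-induced retro-aldol cleavage, C8' epimerisation or β-elimination of the open-chain β-hydroxy ester before the hindered secondary alkoxide couples, because the C8' hydrogen is acidic and the coupling needs heat. Any erythro adduct carried over from step 2 would appear here as the cis ring isomer and is removed by chromatography. The fallback removes the ester before the closure and sets out from 6.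
- LiAlH4 (THF, 0 °C, at which the aryl bromide is inert) gives the bromo triol F3.
- TBSCl and imidazole silylate the two primary hydroxyls to give the bis-silyl ether F4.
- The same CuI-catalysed closure, now on a substrate without an acidic C–H or a cleavable aldol unit, gives the silylated benzodioxane F5.
- TBAF in THF comes back to the route at 8.

**Step 7.** The most likely failure is ionisation of the C7'–O5 benzylic ether by the Lewis acid, leading to ring opening or C7' epimerisation, together with chloride addition to the enal. The para oxygen stabilises a cation at C7', and the enal binds BCl3. The fallback removes the benzyl group before any reducible or acid-sensitive group is present and sets out from 7.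
- Hydrogenolysis (H2, 10% Pd/C, EtOAc, rt, stopped once the benzyl ether is consumed) gives the phenol diester F6.
- LiAlH4 (one extra equivalent for the phenol) gives the phenol diol F7.
- MnO2 gives the phenol aldehyde F8.
- The Wittig reaction with Ph3P=CHCHO, which tolerates the remote phenol, comes back to the route at 11.

**Step 6.** The most likely failure is a second homologation of the product enal to the dienal, or incomplete conversion of the electron-rich aldehyde, because product and substrate have similar reactivity towards the ylide. The fallback sets out from 9.
- Horner–Wadsworth–Emmons olefination with triethyl phosphonoacetate (LiCl, DBU, MeCN), which cannot over-react, gives the (E)-cinnamate ester F9.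
- iBu2AlH (CH2Cl2, −78 °C) gives the allylic alcohol F10.
- MnO2, selective for the allylic over the C9' alcohol, comes back to the route at 10.

## Further compounds

F1 | step 2 | methyl 4-{2-[(4R)-4-benzyl-2-oxo-1,3-oxazolidin-3-yl]-2-oxoethoxy}-3-bromo-5-methoxybenzoate | COC(=O)c1cc(Br)c(OCC(=O)N2[C@H](Cc3ccccc3)COC2=O)c(OC)c1
F2 | step 2 | methyl 4-{[(2R,3S)-1-[(4R)-4-benzyl-2-oxo-1,3-oxazolidin-3-yl]-3-[4-(benzyloxy)-3-methoxyphenyl]-3-hydroxy-1-oxopropan-2-yl]oxy}-3-bromo-5-methoxybenzoate | COc1cc([C@H](O)[C@@H](Oc2c(Br)cc(C(=O)OC)cc2OC)C(=O)N2[C@H](Cc3ccccc3)COC2=O)ccc1OCc1ccccc1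
F3 | step 3 | (1S,2S)-1-[4-(benzyloxy)-3-methoxyphenyl]-2-[2-bromo-4-(hydroxymethyl)-6-methoxyphenoxy]propane-1,3-diol | COc1cc([C@H](O)[C@@H](Oc2c(Br)cc(CO)cc2OC)CO)ccc1OCc1ccccc1
F4 | step 3 | (1S,2S)-1-[4-(benzyloxy)-3-methoxyphenyl]-2-[2-bromo-4-({[tert-butyl(dimethyl)silyl]oxy}methyl)-6-methoxyphenoxy]-3-{[tert-butyl(dimethyl)silyl]oxy}propan-1-ol | COc1cc([C@H](O)[C@@H](Oc2c(Br)cc(CO[Si](C)(C)C(C)(C)C)cc2OC)CO[Si](C)(C)C(C)(C)C)ccc1OCc1ccccc1
F5 | step 3 | (2S,3S)-3-[4-(benzyloxy)-3-methoxyphenyl]-2,6-bis({[tert-butyl(dimethyl)silyl]oxy}methyl)-8-methoxy-2,3-dihydro-1,4-benzodioxine | COc1cc([C@@H]2Oc3cc(CO[Si](C)(C)C(C)(C)C)cc(OC)c3O[C@H]2CO[Si](C)(C)C(C)(C)C)ccc1OCc1ccccc1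
F6 | step 7 | 2-ethyl 6-methyl (2R,3S)-3-(4-hydroxy-3-methoxyphenyl)-8-methoxy-2,3-dihydro-1,4-benzodioxine-2,6-dicarboxylate | COc1cc([C@@H]2Oc3cc(C(=O)OC)cc(OC)c3O[C@H]2C(=O)OCC)ccc1O
F7 | step 7 | [(2S,3S)-3-(4-hydroxy-3-methoxyphenyl)-8-methoxy-2,3-dihydro-1,4-benzodioxine-2,6-diyl]dimethanol | COc1cc([C@@H]2Oc3cc(CO)cc(OC)c3O[C@H]2CO)ccc1O
F8 | step 7 | (2S,3S)-3-(4-hydroxy-3-methoxyphenyl)-2-(hydroxymethyl)-8-methoxy-2,3-dihydro-1,4-benzodioxine-6-carbaldehyde | COc1cc([C@@H]2Oc3cc(C=O)cc(OC)c3O[C@H]2CO)ccc1O
F9 | step 6 | ethyl (2E)-3-[(2S,3S)-3-[4-(benzyloxy)-3-methoxyphenyl]-2-(hydroxymethyl)-8-methoxy-2,3-dihydro-1,4-benzodioxin-6-yl]prop-2-enoate | COc1cc([C@@H]2Oc3cc(/C=C/C(=O)OCC)cc(OC)c3O[C@H]2CO)ccc1OCc1ccccc1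
F10 | step 6 | (2E)-3-[(2S,3S)-3-[4-(benzyloxy)-3-methoxyphenyl]-2-(hydroxymethyl)-8-methoxy-2,3-dihydro-1,4-benzodioxin-6-yl]prop-2-en-1-ol | COc1cc([C@@H]2Oc3cc(/C=C/CO)cc(OC)c3O[C@H]2CO)ccc1OCc1ccccc1
A1 | alternative 1 | methyl (2S,3S)-2-({[tert-butyl(dimethyl)silyl]oxy}methyl)-3-(4-hydroxy-3-methoxyphenyl)-8-methoxy-2,3-dihydro-1,4-benzodioxine-6-carboxylate | COc1cc([C@@H]2Oc3cc(C(=O)OC)cc(OC)c3O[C@H]2CO[Si](C)(C)C(C)(C)C)ccc1O
A2 | alternative 1 | methyl 4-{[(2R)-1-{[tert-butyl(dimethyl)silyl]oxy}-3-(4-hydroxy-3-methoxyphenyl)propan-2-yl]oxy}-3-hydroxy-5-methoxybenzoate | COc1cc(C[C@H](CO[Si](C)(C)C(C)(C)C)Oc2c(O)cc(C(=O)OC)cc2OC)ccc1O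
A3 | alternative 2 | methyl 4-{[2-(4-acetoxy-3-methoxyphenyl)oxetan-3-yl]oxy}-3-methoxy-5-(methoxymethoxy)benzoate (racemic, C7' epimers, drawn with the C8' configuration that would be carried forward) | COc1cc(C2OC[C@@H]2Oc2c(OC)cc(C(=O)OC)cc2OCOC)ccc1OC(C)=O
A4 | alternative 2 | methyl 3-methoxy-5-(methoxymethoxy)-4-(vinyloxy)benzoate | C=COc1c(OC)cc(C(=O)OC)cc1OCOC
A5 | alternative 2 | 4-formyl-2-methoxyphenyl acetate | COc1cc(C=O)ccc1OC(C)=O
A6 | alternative 3 | methyl (2R,3S)-3-[4-(benzyloxy)-3-methoxyphenyl]-6-formyl-8-methoxy-2,3-dihydro-1,4-benzodioxine-2-carboxylate | COc1cc([C@@H]2Oc3cc(C=O)cc(OC)c3O[C@H]2C(=O)OC)ccc1OCc1ccccc1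
A7 | alternative 3 | methyl (2R,3S)-3-[4-(benzyloxy)-3-methoxyphenyl]-2,3-dihydroxypropanoate | COc1cc([C@H](O)[C@@H](O)C(=O)OC)ccc1OCc1ccccc1
A8 | alternative 3 | 3-bromo-4-fluoro-5-methoxybenzaldehyde | COc1cc(C=O)cc(Br)c1F
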